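The retrosynthesis cuts the two ArO–Bn bonds and the CH2O–Si bond, takes the aroyl C=O back to an exocyclic C4=CH–aryl alkene, then cuts ring bond C3–C4, the alkyne–aryl bond, ether bond O1–C5 and the C2–C3 bond (aldehyde plus vinyl metal).
Enabling feature: in the oxolane O1–C2(aryl)–C3(CH2OH)–C4(aroyl)–C5H2, C3 bears a CH2–O arm and is bonded to C4, so C3 and this arm map onto a terminal oxirane. Reductive opening puts a radical on C3, and the chain C3–C2–O1–C5–C4 places it at 5-exo distance from an alkyne carbon C4 whose other carbon is the future ketone carbon with its arene.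
Forward, the chain is joined at C2–C3 (Grignard), O1–C5 (etherification) and aryl–alkyne (Sonogashira) and then epoxidised. The only ring, the oxolane, closes in step 6, after which the benzylidene becomes the aryl ketone and the masks come off.
Stereochemistry: C2 comes from a lipase resolution of the allylic alcohol. C3 comes from control by C2 in the radical ring closure, where both oxirane epimers converge. C4 comes from base equilibration next to the ketone to the all-trans oxolane.

Key step: step 6

Remark: ring atoms are numbered O1, C2 (aryl), C3 (CH2O arm), C4 (aroyl), C5 throughout. Ar is 3-(benzyloxy)-4-methoxyphenyl. The target is (2S,3R,4S), that is 2,3-trans and 3,4-trans. The four starting materials are taken as catalogue chemicals.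

Step 1
Reactants: 1 3-(benzyloxy)-4-methoxybenzaldehyde; 2 vinylmagnesium bromide
Product: 3 (±)-1-[3-(benzyloxy)-4-methoxyphenyl]prop-2-en-1-ol
Conditions: THF, 0 °C; then aq NH4Cl
Reagents that add atoms: vinylmagnesium bromide (2), C=C[Mg]Br
Why: Grignard 1,2-addition of a vinyl nucleophile to a non-enolisable aromatic aldehyde forms C2–C3 reliably, and the carbinol centre (future C2) is made racemic on purpose.

Step 2
Reactants: 3 (±)-1-[3-(benzyloxy)-4-methoxyphenyl]prop-2-en-1-ol
Product: 4 (S)-1-[3-(benzyloxy)-4-methoxyphenyl]prop-2-en-1-ol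
Conditions: immobilised Candida antarctica lipase B, vinyl acetate, MTBE, 30 °C, stopped slightly past half conversion; chromatography
Reagents that add atoms: none
Why: In this lipase-catalysed kinetic resolution by irreversible transesterification, aryl is the large and vinyl the medium group, so the enzyme should acylate the R alcohol and leave the S alcohol, which fixes C2 and is separable from the acetate.

Step 3
Reactants: 4 (S)-1-[3-(benzyloxy)-4-methoxyphenyl]prop-2-en-1-ol; 5 propargyl bromide
Product: 6 2-(benzyloxy)-1-methoxy-4-[(1S)-1-(prop-2-yn-1-yloxy)prop-2-en-1-yl]benzene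
Conditions: NaH, cat. Bu4NI, THF–DMF, 0 °C → rt
Reagents that add atoms: propargyl bromide (5), C#CCBr
Why: Williamson ether synthesis on a reactive propargylic bromide forms O1–C5, and the C2–O bond is never broken, so the configuration is kept.

Step 4
Reactants: 6 2-(benzyloxy)-1-methoxy-4-[(1S)-1-(prop-2-yn-1-yloxy)prop-2-en-1-yl]benzene; 7 2-(benzyloxy)-4-bromo-1-methoxybenzene
Product: 8 (S)-1,6-enyne ArCH(CH=CH2)–O–CH2–C≡C–Ar, that is 2-(benzyloxy)-4-[(1S)-1-({3-[3-(benzyloxy)-4-methoxyphenyl]prop-2-yn-1-yl}oxy)prop-2-en-1-yl]-1-methoxybenzene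
Conditions: cat. PdCl2(PhCN)2, cat. P(t-Bu)3, cat. CuI, HN(i-Pr)2, dioxane, rt, under argon
Reagents that add atoms: 2-(benzyloxy)-4-bromo-1-methoxybenzene (7), COc1ccc(Br)cc1OCc1ccccc1
Why: In this Sonogashira coupling the bulky electron-rich phosphine allows oxidative addition of the electron-rich aryl bromide at room temperature, while the allylic ether, the terminal alkene and the stereocentre are spectators.

Step 5
Reactants: 8 (S)-1,6-enyne ArCH(CH=CH2)–O–CH2–C≡C–Ar
Product: 9 2-[(R)-[3-(benzyloxy)-4-methoxyphenyl]({3-[3-(benzyloxy)-4-methoxyphenyl]prop-2-yn-1-yl}oxy)methyl]oxirane, both epimers at the oxirane carbon (same spatial arrangement at the benzylic carbon as in 8; the descriptor changes only through the priority rules)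
Conditions: mCPBA, CH2Cl2, 0 °C → rt
Reagents that add atoms: 3-chloroperoxybenzoic acid, O=C(OO)c1cccc(Cl)c1
Why: Prilezhaev epoxidation takes the only alkene because the aryl alkyne and the alkoxyarenes react far more slowly with a peracid, and the lack of facial control is harmless since the new centre is erased in step 6.

Step 6
Reactants: 9 epoxy propargyl ether (oxirane epimers)
Product: 10 {(2S,3R)-2-[3-(benzyloxy)-4-methoxyphenyl]-4-[3-(benzyloxy)-4-methoxybenzylidene]oxolan-3-yl}methanol, E/Z mixture
Conditions: Cp2TiCl2 (2.5 equiv), Zn dust, deoxygenated THF, rt, the green Ti(III) solution added slowly to 9; then 1 M HCl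
Reagents that add atoms: none
Why: Titanocene(III) chloride, made in the flask from Cp2TiCl2 and zinc, binds the oxirane oxygen and transfers one electron, which cleaves the C–O bond at the substituted carbon and gives the secondary β-titanoxy radical at C3 rather than the primary one. This radical adds to the proximal alkyne carbon C4, forming C3–C4 and closing the oxolane in the 5-exo-dig mode, and the aryl-stabilised vinyl radical is then reduced by a second Ti(III) and protonated on work-up (or takes hydrogen from THF), so the benzylidene should arise as an E/Z mixture. The closest known reaction type is the titanocene(III)-mediated reductive epoxide opening and radical cyclisation of epoxy allyl and propargyl ethers to 3-(hydroxymethyl)oxolanes. The only new stereocentre, C3, is controlled by C2: the radical carbon is planar, so both oxirane epimers give the same intermediate, and in the envelope-like transition state the C2 aryl sits pseudo-equatorial while the bulky titanoxymethyl arm turns to the opposite face, which should give the 2,3-trans (2S,3R) product. The step needs ring closure to outrun capture of the C3 radical by Ti(III) (which would deoxygenate back to 8) and exo attack to beat endo attack; the aryl group on the distal alkyne carbon speeds up and directs exo attack, and slow addition keeps the Ti(III) concentration low.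

Step 7
Reactants: 10 {(2S,3R)-2-Ar-4-(Ar-methylidene)oxolan-3-yl}methanol
Product: 11 tert-butyl({(2S,3R)-2-Ar-4-(Ar-methylidene)oxolan-3-yl}methoxy)dimethylsilane, E/Z mixture
Conditions: TBSCl, imidazole, CH2Cl2, rt
Reagents that add atoms: tert-butyldimethylsilyl chloride, CC(C)(C)[Si](C)(C)Cl
Why: Standard silylation of an unhindered primary alcohol masks it, so that only the benzylic alcohol made in step 8 is oxidised in step 9.

Step 8
Reactants: 11 TBS ether of the benzylidene oxolane
Product: 13 (2S,3R)-2-Ar-3-(TBSOCH2)-4-[Ar(hydroxy)methyl]oxolane, mixture at C4 and at the carbinol carbon, via benzylic alkylborane 12 (not isolated)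
Conditions: BH3·THF, THF, 0 °C → rt; then NaOH, H2O2, 0 °C
Reagents that add atoms: hydrogen peroxide, OO (carbinol oxygen); borane as its THF complex, B (boron, present in 12 only)
Why: In this hydroboration–oxidation boron goes to the less substituted benzylic alkene carbon and hydrogen to the fully substituted C4, oxidation with retention gives the benzylic alcohol, and the outcome at both new centres is irrelevant because one is removed in step 9 and the other equilibrated in step 10.

Step 9
Reactants: 13 benzylic alcohol (diastereomer mixture)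
Product: 14 [3-(benzyloxy)-4-methoxyphenyl][(2S,3R)-2-Ar-3-(TBSOCH2)oxolan-4-yl]methanone, both C4 epimers
Conditions: Dess–Martin periodinane, CH2Cl2, 0 °C → rt
Reagents that add atoms: none
Why: Dess–Martin oxidation of a secondary benzylic alcohol runs under mild, nearly neutral conditions that leave the silyl ether, the benzyl ethers and the benzylic ring ether untouched.

Step 10
Reactants: 14 aryl ketone (C4 epimers)
Product: 15 [3-(benzyloxy)-4-methoxyphenyl][(2S,3R,4S)-2-Ar-3-(TBSOCH2)oxolan-4-yl]methanone (all-trans)
Conditions: cat. NaOMe, MeOH–THF, rt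
Reagents that add atoms: none
Why: Base-catalysed epimerisation through the enolate moves the only acidic stereocentre to the thermodynamically preferred 3,4-trans (4S) arrangement, while β-elimination of O1 is held back because the C5–O1 bond lies near the nodal plane of the exocyclic enolate (the reverse of a 5-endo-trig closure) and the protic medium reprotonates quickly.

Step 11
Reactants: 15 all-trans silyl-protected ketone
Product: 16 [3-(benzyloxy)-4-methoxyphenyl][(2S,3R,4S)-2-Ar-3-(hydroxymethyl)oxolan-4-yl]methanone
Conditions: HF·pyridine, THF, 0 °C → rt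
Reagents that add atoms: none
Why: Fluoride-driven cleavage of the primary TBS ether in a mildly acidic medium avoids enolate formation, so C4 stays as set, and the trans keto alcohol cannot close to a hemiketal.

Step 12
Reactants: 16 bis-benzyl ether of the target
Product: 17 (3-hydroxy-4-methoxyphenyl)[(2S,3R,4S)-2-(3-hydroxy-4-methoxyphenyl)-3-(hydroxymethyl)oxolan-4-yl]methanone (CNP0234761.1)
Conditions: H2 (1 atm), 10% Pd/C, EtOAc, rt, stopped when 16 is consumed
Reagents that add atoms: none
Why: In this catalytic hydrogenolysis aryl benzyl ethers are cleaved much faster than the electron-rich aryl ketone is reduced or the C2–O1 benzylic bond is broken, so a short run in an acid-free aprotic solvent should free both phenols with all three stereocentres intact.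

Compound list
1 | 3-(benzyloxy)-4-methoxybenzaldehyde | O=Cc1ccc(OC)c(OCc2ccccc2)c1 | starting material
2 | vinylmagnesium bromide | C=C[Mg]Br | starting material
3 | (±)-1-[3-(benzyloxy)-4-methoxyphenyl]prop-2-en-1-ol | C=CC(O)c1ccc(OC)c(OCc2ccccc2)c1 | intermediate
4 | (S)-1-[3-(benzyloxy)-4-methoxyphenyl]prop-2-en-1-ol | O[C@H](c1ccc(OC)c(OCc2ccccc2)c1)C=C | intermediate
5 | propargyl bromide | C#CCBr | starting material
6 | 2-(benzyloxy)-1-methoxy-4-[(1S)-1-(prop-2-yn-1-yloxy)prop-2-en-1-yl]benzene | C#CCO[C@H](c1ccc(OC)c(OCc2ccccc2)c1)C=C | intermediate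
7 | 2-(benzyloxy)-4-bromo-1-methoxybenzene | COc1ccc(Br)cc1OCc1ccccc1 | starting material
8 | (S)-1,6-enyne ArCH(CH=CH2)OCH2C≡CAr | COc1ccc(C#CCO[C@H](c2ccc(OC)c(OCc3ccccc3)c2)C=C)cc1OCc1ccccc1 | intermediate
9 | epoxy propargyl ether, benzylic carbon R, oxirane carbon both epimers | COc1ccc(C#CCO[C@H](c2ccc(OC)c(OCc3ccccc3)c2)C2CO2)cc1OCc1ccccc1 | intermediate
10 | {(2S,3R)-2-Ar-4-(Ar-methylidene)oxolan-3-yl}methanol, E/Z | COc1ccc(C=C2CO[C@H](c3ccc(OC)c(OCc4ccccc4)c3)[C@H]2CO)cc1OCc1ccccc1 | intermediate
11 | TBS ether of 10, E/Z | COc1ccc(C=C2CO[C@H](c3ccc(OC)c(OCc4ccccc4)c3)[C@H]2CO[Si](C)(C)C(C)(C)C)cc1OCc1ccccc1 | intermediate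
12 | benzylic alkylborane from 11 (not isolated) | COc1ccc(C(B)C2CO[C@H](c3ccc(OC)c(OCc4ccccc4)c3)[C@H]2CO[Si](C)(C)C(C)(C)C)cc1OCc1ccccc1 | intermediate
13 | (2S,3R)-2-Ar-3-(TBSOCH2)-4-[Ar(hydroxy)methyl]oxolane, mixture at C4 and carbinol carbon | COc1ccc(C(O)C2CO[C@H](c3ccc(OC)c(OCc4ccccc4)c3)[C@H]2CO[Si](C)(C)C(C)(C)C)cc1OCc1ccccc1 | intermediate
14 | (2S,3R)-4-aroyl oxolane TBS ether, both C4 epimers | COc1ccc(C(=O)C2CO[C@H](c3ccc(OC)c(OCc4ccccc4)c3)[C@H]2CO[Si](C)(C)C(C)(C)C)cc1OCc1ccccc1 | intermediate
15 | (2S,3R,4S)-4-aroyl oxolane TBS ether, all-trans | COc1ccc(C(=O)[C@@H]2CO[C@H](c3ccc(OC)c(OCc4ccccc4)c3)[C@H]2CO[Si](C)(C)C(C)(C)C)cc1OCc1ccccc1 | intermediate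
16 | (2S,3R,4S)-keto alcohol, bis-benzyl ether | COc1ccc(C(=O)[C@@H]2CO[C@H](c3ccc(OC)c(OCc4ccccc4)c3)[C@H]2CO)cc1OCc1ccccc1 | intermediate
17 | (3-hydroxy-4-methoxyphenyl)[(2S,3R,4S)-2-(3-hydroxy-4-methoxyphenyl)-3-(hydroxymethyl)oxolan-4-yl]methanone | COc1ccc(C(=O)[C@@H]2CO[C@H](c3ccc(OC)c(O)c3)[C@H]2CO)cc1O | target

Total step count: 12. Longest linear sequence: 12 steps (1 → 17).

Steps most likely to fail

Step 6. The C3 radical may be captured by Ti(III) before it cyclises, which leads to deoxygenation, or the epoxide may be opened by a Lewis-acid pathway instead of by electron transfer. The fallback sets out from 8 and returns at 11, so step 7 is skipped. The alkene of 8 is dihydroxylated (cat. OsO4, NMO; the internal aryl alkyne reacts much more slowly) to the 1,2-diol F1 as both carbinol epimers. The primary hydroxyl is silylated selectively (TBSCl, imidazole) to the mono-TBS ether F2. The secondary hydroxyl is converted with 1,1'-thiocarbonyldiimidazole into the imidazolylthiocarbonate F3. Bu3SnH and AIBN in dilute refluxing toluene then generate the same planar C3 radical by Barton–McCombie-type C–O homolysis. No reducing metal is present to intercept it, and 5-exo-dig closure followed by hydrogen transfer from the stannane should give 11.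

Step 8. Borane addition to the hindered trisubstituted alkene may be slow, or part of the boron may be placed on C4 and followed by β-elimination of O1 with ring opening. The fallback sets out from 11 and returns at 14. OsO4/NMO dihydroxylation of the benzylidene gives the C4-tertiary, benzylic-secondary diol F4. Oxidation of the only oxidisable hydroxyl (SO3·pyridine, DMSO, Et3N) gives the α-hydroxy ketone F5. SmI2 in THF–MeOH at −78 °C then cleaves the α C–O bond reductively through the ketyl and samarium enolate to the ketone 14, whose C4 mixture is equilibrated in step 10 as before.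

Step 12. Reduction may run on, with hydrogenolysis of the C2–O1 benzylic ring bond or reduction of the aryl ketone competing with debenzylation. The fallback sets out from 16 and ends directly at 17. It replaces reduction by a non-reductive benzyl transfer: BCl3 with pentamethylbenzene as cation scavenger in CH2Cl2 at −78 °C, then a methanol quench. A ketone cannot be reduced under these conditions, and the low temperature should spare the ring ether and the methyl ethers.

Further compounds
F1 | step 6 | (3R)-3-Ar-3-{[3-Ar-prop-2-yn-1-yl]oxy}propane-1,2-diol, both C2 epimers | COc1ccc(C#CCO[C@H](c2ccc(OC)c(OCc3ccccc3)c2)C(O)CO)cc1OCc1ccccc1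
F2 | step 6 | primary mono-TBS ether of F1 | COc1ccc(C#CCO[C@H](c2ccc(OC)c(OCc3ccccc3)c2)C(O)CO[Si](C)(C)C(C)(C)C)cc1OCc1ccccc1
F3 | step 6 | O-(secondary alkyl) imidazole-1-carbothioate of F2 | COc1ccc(C#CCO[C@H](c2ccc(OC)c(OCc3ccccc3)c2)C(CO[Si](C)(C)C(C)(C)C)OC(=S)n2ccnc2)cc1OCc1ccccc1
F4 | step 8 | (2S,3R)-2-Ar-3-(TBSOCH2)-4-hydroxy-4-[Ar(hydroxy)methyl]oxolane, diastereomer mixture | COc1ccc(C(O)C2(O)CO[C@H](c3ccc(OC)c(OCc4ccccc4)c3)[C@H]2CO[Si](C)(C)C(C)(C)C)cc1OCc1ccccc1
F5 | step 8 | (2S,3R)-2-Ar-3-(TBSOCH2)-4-hydroxy-4-aroyloxolane, C4 epimers | COc1ccc(C(=O)C2(O)CO[C@H](c3ccc(OC)c(OCc4ccccc4)c3)[C@H]2CO[Si](C)(C)C(C)(C)C)cc1OCc1ccccc1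
F0 | step 12 | none | none
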